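Ring B of the tetralin is cut at both of its aryl bonds, C4–C4a and C1–C8a. This leaves 4,5-dimethoxybenzyne and a four-carbon 2-oxygenated diene (C1–C4). The key step is an aryne Diels–Alder reaction that closes ring B, makes both bonds and sets C1 in one operation. It exploits two features. The 6,7-dimethoxy pattern of ring A makes C4a and C8a equivalent, so no regiochemistry arises. The 1,3-relationship of O–C2 and O–C1′ lets a di-tert-butylsilylene tie enol and carbinol oxygens into a flat ring. The precursor is thus an enantiopure 6-vinyl-4-styryl-4H-1,3,2-dioxasiline, whose C1′ stereocentre steers the aryne. C2 emerges as a masked ketone.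

Key step: step 4

Numbering remark: the tetralin numbering of the target is used for all compounds. Ring atoms are C1 (benzylic CH), C2 (ring carbinol), C3, C4 (benzylic CH2), C4a and C8a; the side chain is C1′ (carbinol) and C2′=C3′.

Assumption: the sense of induction of the catalyst in step 2 is assigned by analogy with simple conjugated aldehydes. Both mirror-image forms of the catalyst are accessible, so the form that attacks the Si face of enal 2 is the one used.

Step 1
Reactants: 1 (E)-3-(4-hydroxyphenyl)prop-2-enal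
Product: 2 (E)-3-[4-(tert-butyldimethylsilyloxy)phenyl]prop-2-enal
Conditions: TBSCl (1.2 equiv), imidazole (2 equiv), CH2Cl2, 0 °C → rt
Reagents that add atoms: tert-butyldimethylsilyl chloride, CC(C)(C)[Si](C)(C)Cl
Why: Imidazole-promoted O-silylation of a phenol (silyl ether protection) masks the acidic OH through the Lewis acid, silyl triflate and organolithium steps, and the group falls together with the silylene in step 5.

Step 2
Reactants: 2 (E)-3-[4-(tert-butyldimethylsilyloxy)phenyl]prop-2-enal; 3 2-(trimethylsilyloxy)buta-1,3-diene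
Product: 5 (5S,6E)-7-[4-(tert-butyldimethylsilyloxy)phenyl]-5-hydroxyhepta-1,6-dien-3-one, via trichlorosilyl aldolate 4 (not isolated)
Conditions: SiCl4 (1.5 equiv), (S,S)-bisphosphoramide [pentane-1,5-diylbis(N-methylamido)-linked bis(N,N′-dimethyl-1,1′-binaphthyl-2,2′-diamine phosphoramide)] (5 mol %), i-Pr2NEt (0.2 equiv), CH2Cl2, −78 °C; then sat. aq NaHCO3
Reagents that add atoms: silicon tetrachloride, Cl[Si](Cl)(Cl)Cl (its SiCl3 group is carried by 4 only and is lost on work-up)
Why: In this catalytic enantioselective Mukaiyama aldol addition the chiral phosphoramide-bound trichlorosilyl cation binds the conjugated aldehyde and exposes its Si face to the enol silane terminus of 3, which should set C1′ (5S in 5) by 1,2-addition, a reaction type established for methyl ketone enol silanes and cinnamaldehydes.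

Step 3
Reactants: 5 (5S,6E)-7-[4-(tert-butyldimethylsilyloxy)phenyl]-5-hydroxyhepta-1,6-dien-3-one
Product: 7 (4R)-2,2-di-tert-butyl-4-{(E)-2-[4-(tert-butyldimethylsilyloxy)phenyl]ethenyl}-6-ethenyl-4H-1,3,2-dioxasiline, via silyl triflate 6 (not isolated)
Conditions: t-Bu2Si(OTf)2 (1.1 equiv), Et3N (4 equiv), CH2Cl2 (0.02 M), −78 → 0 °C
Reagents that add atoms: di-tert-butylsilyl bis(trifluoromethanesulfonate), CC(C)(C)[Si](OS(=O)(=O)C(F)(F)F)(OS(=O)(=O)C(F)(F)F)C(C)(C)C
Why: O-silylation of the carbinol gives 6, whose remaining Si–OTf group silylates the ketone oxygen intramolecularly while Et3N removes a proton from C1, the only enolisable position; this is the silyl triflate/amine soft enolisation used to make 2-silyloxybutadienes from vinyl ketones, ring closure fixes the Z enol geometry, and C1′ is untouched.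

Step 4
Reactants: 7 (4R)-2,2-di-tert-butyl-4-{(E)-2-[4-(tert-butyldimethylsilyloxy)phenyl]ethenyl}-6-ethenyl-4H-1,3,2-dioxasiline; 8 1,2-dibromo-4,5-dimethoxybenzene
Product: 11 (1R,10bR)-3,3-di-tert-butyl-1-{(E)-2-[4-(tert-butyldimethylsilyloxy)phenyl]ethenyl}-8,9-dimethoxy-6,10b-dihydro-1H-naphtho[1,2-e][1,3,2]dioxasiline (a 6,7-dimethoxy-1,4-dihydronaphthalene whose C2 enol oxygen is joined to the C1′ oxygen through Si(t-Bu)2; 1R and 1′R in tetralin numbering; C8a trans to styryl on the heterocycle), via 2-bromo-4,5-dimethoxyphenyllithium 9 (not isolated), via 4,5-dimethoxybenzyne 10 (not isolated)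
Conditions: 8 (3.0 equiv), n-BuLi (2.8 equiv, hexanes, added over 2 h), toluene–THF 4:1, −78 → 0 °C
Reagents that add atoms: n-butyllithium, [Li]CCCC (its lithium is carried by 9 only)
Why: Bromine–lithium exchange converts 8 into 9, which expels LiBr to give aryne 10, and 10 adds suprafacially to C1 and C4 of the s-cis 2-silyloxydiene of 7 in a concerted, strongly exothermic [4+2] cycloaddition. The closest known reaction type is the aryne Diels–Alder reaction of 2-silyloxybuta-1,3-dienes and of acyclic 1-substituted dienes, including arynes released from 1,2-dihaloarenes by n-BuLi. Ring B is closed as an intermolecular [4+2] annulation in which C4–C4a and C1–C8a form together, and the resulting C2=C3 enol silane is regiodefined. The only new stereocentre, C1, is controlled by C1′: the nearly flat dioxasiline ring holds the small C1′–H on one face and the styryl group on the other, just where the ortho C–H of the incoming aryne (later C8–H) must pass, so bonding should occur anti to the styryl group and place C8a and styryl trans on the heterocycle, which is the C1/C1′ relationship of the target. Regioselectivity is not needed because 10 is symmetric; the step needs periselectivity over ene reaction, [2+2] addition at the enol ether and attack on the styrene, and this is secured by the electron-rich diene, by the 2-oxy substituent that favours the s-cis rotamer and by the ring-locked Z enol geometry that leaves only hydrogen in the inside positions. Compound 7 holds no carbonyl or acidic group for organolithium species to attack, and 8 is kept in slight excess over n-BuLi so that no base is left to isomerise or aromatise the 1,4-dihydronaphthalene.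

Step 5
Reactants: 11 silylene-bridged cycloadduct
Product: 12 (1R)-1-[(1R,2E)-1-hydroxy-3-(4-hydroxyphenyl)prop-2-en-1-yl]-6,7-dimethoxy-3,4-dihydronaphthalen-2(1H)-one
Conditions: Bu4NF (4 equiv), AcOH (4 equiv), THF, 0 °C
Reagents that add atoms: none
Why: Fluoride-mediated desilylation cleaves the aryl silyl ether and both Si–O bonds of the silylene, the liberated enol is protonated at C3 (no stereocentre), and the acetic acid buffer keeps the medium near neutral so that the benzylic α-stereocentre C1 and the aldol linkage should survive.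

Step 6
Reactants: 12 (1R)-1-[(1R,2E)-1-hydroxy-3-(4-hydroxyphenyl)prop-2-en-1-yl]-6,7-dimethoxy-3,4-dihydronaphthalen-2(1H)-one
Product: 13 (1S,2R)-1-[(1R,2E)-1-hydroxy-3-(4-hydroxyphenyl)prop-2-en-1-yl]-6,7-dimethoxy-1,2,3,4-tetrahydronaphthalen-2-ol
Conditions: NaBH4 (2 equiv), MeOH–THF 1:1, −78 → −40 °C; then sat. aq NH4Cl
Reagents that add atoms: none
Why: This is a diastereoselective borohydride reduction under steric approach control: peri strain with C8–H holds the branched C1 side chain pseudo-axial, so external hydride should attack C2 axially from the opposite face and leave the new hydroxyl cis to the side chain (2R), the known outcome for 1-substituted 2-tetralones, whereas a hydroxyl-directed reagent is avoided because it would deliver hydride from the side-chain face.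

Compound list

| No. | Name | SMILES | Role |
|---|---|---|---|
| 1 | (E)-3-(4-hydroxyphenyl)prop-2-enal | O=C/C=C/c1ccc(O)cc1 | starting material |
| 2 | (E)-3-[4-(tert-butyldimethylsilyloxy)phenyl]prop-2-enal | O=C/C=C/c1ccc(O[Si](C)(C)C(C)(C)C)cc1 | intermediate |
| 3 | 2-(trimethylsilyloxy)buta-1,3-diene | C=CC(=C)O[Si](C)(C)C | starting material |
| 4 | trichlorosilyl ether of 5 (trichlorosilyl aldolate) | C=CC(=O)C[C@H](O[Si](Cl)(Cl)Cl)/C=C/c1ccc(O[Si](C)(C)C(C)(C)C)cc1 | intermediate |
| 5 | (5S,6E)-7-[4-(tert-butyldimethylsilyloxy)phenyl]-5-hydroxyhepta-1,6-dien-3-one | C=CC(=O)C[C@H](O)/C=C/c1ccc(O[Si](C)(C)C(C)(C)C)cc1 | intermediate |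
| 6 | di-tert-butyl(trifluoromethanesulfonyloxy)silyl ether of 5 | C=CC(=O)C[C@H](O[Si](OS(=O)(=O)C(F)(F)F)(C(C)(C)C)C(C)(C)C)/C=C/c1ccc(O[Si](C)(C)C(C)(C)C)cc1 | intermediate |
| 7 | (4R)-2,2-di-tert-butyl-4-{(E)-2-[4-(tert-butyldimethylsilyloxy)phenyl]ethenyl}-6-ethenyl-4H-1,3,2-dioxasiline | C=CC1=C[C@@H](/C=C/c2ccc(O[Si](C)(C)C(C)(C)C)cc2)O[Si](C(C)(C)C)(C(C)(C)C)O1 | intermediate |
| 8 | 1,2-dibromo-4,5-dimethoxybenzene | COc1cc(Br)c(Br)cc1OC | starting material |
| 9 | 2-bromo-4,5-dimethoxyphenyllithium | [Li]c1cc(OC)c(OC)cc1Br | intermediate |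
| 10 | 4,5-dimethoxybenzyne | COC1=CC#CC=C1OC | intermediate |
| 11 | (1R,10bR)-3,3-di-tert-butyl-1-{(E)-2-[4-(tert-butyldimethylsilyloxy)phenyl]ethenyl}-8,9-dimethoxy-6,10b-dihydro-1H-naphtho[1,2-e][1,3,2]dioxasiline | COc1cc2c(cc1OC)[C@H]3C(=CC2)O[Si](C(C)(C)C)(C(C)(C)C)O[C@@H]3/C=C/c1ccc(O[Si](C)(C)C(C)(C)C)cc1 | intermediate |
| 12 | (1R)-1-[(1R,2E)-1-hydroxy-3-(4-hydroxyphenyl)prop-2-en-1-yl]-6,7-dimethoxy-3,4-dihydronaphthalen-2(1H)-one | COc1cc2c(cc1OC)[C@H]([C@H](O)/C=C/c1ccc(O)cc1)C(=O)CC2 | intermediate |
| 13 | (1S,2R)-1-[(1R,2E)-1-hydroxy-3-(4-hydroxyphenyl)prop-2-en-1-yl]-6,7-dimethoxy-1,2,3,4-tetrahydronaphthalen-2-ol | COc1cc2c(cc1OC)[C@H]([C@H](O)/C=C/c1ccc(O)cc1)[C@H](O)CC2 | target |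

Total step count: 6. Longest linear sequence: 6 (1 → 2 → 5 → 7 → 11 → 12 → 13).

Steps most likely to fail

**Risk 1 (step 4).**
- What may go wrong:
  - Facial selectivity may be poor because the transition state of an aryne cycloaddition is early.
  - Material may be diverted into an ene reaction at the doubly allylic C1′–H or into [2+2] addition at the enol ether.
  - Residual base may isomerise or aromatise the 1,4-dihydronaphthalene.
- Fallback: the cycloaddition is kept but relieved of its stereochemical task, which passes to a catalytic anti-aldol addition. The fallback sets out from 8, 3 and 2 and comes back at 12.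
  - Aryne 10, released from 8 as before, is trapped with an excess of the cheap diene 3 to give 6,7-dimethoxy-2-(trimethylsilyloxy)-1,4-dihydronaphthalene F1.
  - Dilute HCl in THF gives 6,7-dimethoxy-3,4-dihydronaphthalen-2(1H)-one F2.
  - Me3SiOTf/Et3N enolises toward the benzylic position to give the conjugated enol silane 6,7-dimethoxy-2-(trimethylsilyloxy)-3,4-dihydronaphthalene F3.
  - SiCl4 with catalytic Hg(OAc)2 exchanges silicon to give 6,7-dimethoxy-2-(trichlorosilyloxy)-3,4-dihydronaphthalene F4.
  - Addition of F4 to 2 is catalysed by the appropriate enantiomer of a stilbenediamine-derived chiral phosphoramide. It runs through a closed chair transition state of the ring-locked E enolate. After NaHCO3 work-up it should give the anti aldol (1R)-1-{(1R,2E)-3-[4-(tert-butyldimethylsilyloxy)phenyl]-1-hydroxyprop-2-en-1-yl}-6,7-dimethoxy-3,4-dihydronaphthalen-2(1H)-one F5.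
  - Bu4NF/AcOH then gives 12.

**Risk 2 (step 5).**
- What may go wrong: once the free β-hydroxy ketone is exposed, epimerisation at the benzylic α-carbon C1, retro-aldol cleavage or dehydration may set in.
- Fallback: the β-oxygen stays blocked while the ketone is present, and a bulky hydride sets C2. The fallback sets out from 11 and comes back at 13, bypassing 12.
  - Oxalic acid in THF–H2O at 0 °C protonates only the enol ether. This gives the ketone that keeps a silanol ether at C1′, (1R)-1-{(1R,2E)-3-[4-(tert-butyldimethylsilyloxy)phenyl]-1-[di-tert-butyl(hydroxy)silyloxy]prop-2-en-1-yl}-6,7-dimethoxy-3,4-dihydronaphthalen-2(1H)-one F6.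
  - LiBH(s-Bu)3 in THF at −78 °C attacks opposite the pseudo-axial side chain to give the cis alcohol (1S,2R)-1-{(1R,2E)-3-[4-(tert-butyldimethylsilyloxy)phenyl]-1-[di-tert-butyl(hydroxy)silyloxy]prop-2-en-1-yl}-6,7-dimethoxy-1,2,3,4-tetrahydronaphthalen-2-ol F7.
  - Bu4NF/AcOH removes both silicon groups to give 13.

**Risk 3 (step 2).**
- What may go wrong:
  - Enantioselectivity may be eroded.
  - The silyloxydiene may be diverted into [4+2] or conjugate addition with the activated enal.
  - The vinyl ketone may be lost by oxa-Michael closure.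
- Fallback: auxiliary control replaces catalyst control, and the vinyl ketone is installed last. The fallback sets out from 2 and comes back at 5.
  - The dilithium enolate of commercial (S)-2-hydroxy-1,2,2-triphenylethyl acetate (LDA, THF, −78 °C or below) adds to 2. This gives the ester (1S)-2-hydroxy-1,2,2-triphenylethyl (3S,4E)-5-[4-(tert-butyldimethylsilyloxy)phenyl]-3-hydroxypent-4-enoate F8, which can be purified as a single diastereomer.
  - MeONHMe·HCl/i-PrMgCl converts F8 into (3S,4E)-5-[4-(tert-butyldimethylsilyloxy)phenyl]-3-hydroxy-N-methoxy-N-methylpent-4-enamide F9.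
  - Vinylmagnesium bromide (THF, −78 → 0 °C, acidic quench) gives 5.

Further compounds
F1 | step 4 | 6,7-dimethoxy-2-(trimethylsilyloxy)-1,4-dihydronaphthalene | COc1cc2c(cc1OC)CC(O[Si](C)(C)C)=CC2
F2 | step 4 | 6,7-dimethoxy-3,4-dihydronaphthalen-2(1H)-one | COc1cc2c(cc1OC)CC(=O)CC2
F3 | step 4 | 6,7-dimethoxy-2-(trimethylsilyloxy)-3,4-dihydronaphthalene | COc1cc2c(cc1OC)C=C(O[Si](C)(C)C)CC2
F4 | step 4 | 6,7-dimethoxy-2-(trichlorosilyloxy)-3,4-dihydronaphthalene | COc1cc2c(cc1OC)C=C(O[Si](Cl)(Cl)Cl)CC2
F5 | step 4 | (1R)-1-{(1R,2E)-3-[4-(tert-butyldimethylsilyloxy)phenyl]-1-hydroxyprop-2-en-1-yl}-6,7-dimethoxy-3,4-dihydronaphthalen-2(1H)-one | COc1cc2c(cc1OC)[C@H]([C@H](O)/C=C/c1ccc(O[Si](C)(C)C(C)(C)C)cc1)C(=O)CC2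
F6 | step 5 | (1R)-1-{(1R,2E)-3-[4-(tert-butyldimethylsilyloxy)phenyl]-1-[di-tert-butyl(hydroxy)silyloxy]prop-2-en-1-yl}-6,7-dimethoxy-3,4-dihydronaphthalen-2(1H)-one | COc1cc2c(cc1OC)[C@H]([C@H](O[Si](O)(C(C)(C)C)C(C)(C)C)/C=C/c1ccc(O[Si](C)(C)C(C)(C)C)cc1)C(=O)CC2
F7 | step 5 | (1S,2R)-1-{(1R,2E)-3-[4-(tert-butyldimethylsilyloxy)phenyl]-1-[di-tert-butyl(hydroxy)silyloxy]prop-2-en-1-yl}-6,7-dimethoxy-1,2,3,4-tetrahydronaphthalen-2-ol | COc1cc2c(cc1OC)[C@H]([C@H](O[Si](O)(C(C)(C)C)C(C)(C)C)/C=C/c1ccc(O[Si](C)(C)C(C)(C)C)cc1)[C@H](O)CC2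
F8 | step 2 | (1S)-2-hydroxy-1,2,2-triphenylethyl (3S,4E)-5-[4-(tert-butyldimethylsilyloxy)phenyl]-3-hydroxypent-4-enoate | O=C(C[C@H](O)/C=C/c1ccc(O[Si](C)(C)C(C)(C)C)cc1)O[C@@H](c1ccccc1)C(O)(c1ccccc1)c1ccccc1
F9 | step 2 | (3S,4E)-5-[4-(tert-butyldimethylsilyloxy)phenyl]-3-hydroxy-N-methoxy-N-methylpent-4-enamide | CON(C)C(=O)C[C@H](O)/C=C/c1ccc(O[Si](C)(C)C(C)(C)C)cc1
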